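Slowness of the exchange between the two substrates is what you look for here: with instant exchange the product's excess stays level, and without it the excess sinks as the favoured left-handed substrate thins.

| setting | alder | oak | maple | flask |
|---|---|---|---|---|
| left-handed substrate | 0.67 M | 1.5 M | 1 M | 1.0 M |
| right-handed substrate | 0.67 M | 1.5 M | 1 M | 1.0 M |
| gas | 54 mM (held) | 54 mM (held) | 54 mM (held) | 54 mM (held) |
| free catalyst | 13 mM | 13 mM | 6.5 mM | 13 mM |
| precatalyst | 1 mM | 1 mM | 1 mM | 1.0 mM |
| remark | run made earlier | run made earlier | run made earlier |  |
| time |  |  |  | 2.5 min |

| run | time / s | left-handed product / % | right-handed product / % |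
|---|---|---|---|
| alder | 15.0 | 4.4 | 1.3 |
| alder | 40.0 | 7.5 | 6.4 |
| alder | 80.0 | 15.4 | 10.6 |
| alder | 120 | 24.3 | 15.8 |
| oak | 10.0 | 1.4 | 1.4 |
| oak | 20.0 | 4.5 | 0.7 |
| oak | 50.0 | 11.7 | 5.5 |
| oak | 120 | 20.8 | 14.0 |
| maple | 30.0 | 4.2 | 4.0 |
| maple | 60.0 | 9.1 | 4.7 |
| maple | 90.0 | 11.3 | 7.4 |
| maple | 120 | 16.8 | 9.8 |

(each reading ± 1 percentage point)

- left-handed product and right-handed product together, in percent of the left-handed substrate and right-handed substrate charged together, at 2.5 min
- excess of left-handed product over right-handed product in the product at 2.5 min
- whether the exchange between left-handed substrate and right-handed substrate keeps pace with the reaction: how far the product's excess at 2.5 min gets from its value without exchange to its value with instant exchange (above 80 % keeps pace, below 20 % hardly takes part, else lags behind)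

- free catalyst is single-handed; left-handed substrate and right-handed substrate are mirror images of each other, charged as a racemate, each of them at the stated concentration
- the numbers in the tables scatter by 1 percentage point (one standard deviation)
- at the start none of the gas is in solution
- an excess is below zero if the other one leads

How far does the flask get? Alder and oak hold the flask's free catalyst and bracket its substrate, and after 120 s they stand at 40.1 % and 34.8 %. Taken as first order they give 0.00392 s⁻¹, so I reckon 44.4 % for the flask.

What lead does the catalyst give? Pool the readings up to 40.0 s in alder, 50.0 s in oak and 90.0 s in maple, and left-handed over right-handed product gives the selectivity factor s, 1.72, the factor by which left-handed substrate outreacts right-handed substrate at equal concentration. Instant exchange holds the excess at 26.5 %.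

And without exchange? Then the fraction of right-handed substrate left is the fraction of left-handed substrate left, raised to 1/s. With half the left-handed substrate gone, conversion is 41.6 % and the excess 20.3 %, close to my flask.

Which line do the runs follow? Alder and oak pooled at 120 s show 20.4 %, 6.1 percentage points below instant exchange. But 1 point of scatter on each reading, carried through both excesses, gives that gap a scatter of 5.6 points, so the runs do not firmly separate the two lines. The pooled reading stands nearer 20.3 % than 26.5 %, so my tentative call is an excess near 20.3 %, with exchange that hardly takes part.

The forecast gives 44 %, 20.5 % and lags behind, noting that “scatter barely separates these”.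

The flask gives 45.1 % and 20.7 %, and its exchange hardly takes part, getting 7.4 % of the way.

    partner + free catalyst + left-handed substrate → free catalyst + left-handed product (k = 21.0 M⁻² s⁻¹)
    partner + free catalyst + right-handed substrate → free catalyst + right-handed product (k = 12.0 M⁻² s⁻¹)
    2 free catalyst ⇌ resting dimer, settled at all times (K = 78.0 M⁻¹)
    partner + precatalyst → racemization catalyst + spent reagent (k = 0.0440 M⁻¹ s⁻¹)
    gas ⇌ partner, rate k5*(csat - [partner]) (kL = 0.400 s⁻¹)
    left-handed substrate + racemization catalyst ⇌ right-handed substrate + racemization catalyst, rate k6*[racemization catalyst]*[left-handed substrate] forward; the back reaction follows from the equilibrium constant (k = 7.40 M⁻¹ s⁻¹)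

In this flask at 2.50 min, racemization catalyst, formed one for one with the 2.23 × 10⁻⁴ M of spent reagent, gives the forward exchange a half-life of 7.00 min. Left-handed substrate's half-life by reaction is then 2.0 min, which is shorter. With s, the 47 % of left-handed substrate left gives this flask 19.8 %, against 20.7 %. The neighbour charged with 0.052 M of free catalyst keeps 24 %, which gives 14.8 %, and that neighbour shows 15.6 %.

The numbers in the tables come from a simulation from invented constants; the scatter is artificial.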